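**Strategy**

The target is disconnected at the C2–C3 bond and at the C1–O bond. Its chain C1(OH)–C2H2–C3H(C4H3) carries one and the same 2,4,5-trimethoxyphenyl ring at C1 (ring A) and at C3 (ring B), which makes the molecule formally a hydrate of the head-to-tail dimer of a single styrene. The key step unites two molecules of 2,4,5-trimethoxystyrene with water in a cationic cascade inside a confined chiral Brønsted acid, making both bonds and both stereocentres (1R,3S) in one operation, with no ring formed. The precursor is the achiral, unprotected styrene itself, obtained by Wittig methylenation of commercial 2,4,5-trimethoxybenzaldehyde.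

Key step: step 2

Remark on the structures: the target SMILES corresponds to (1R,3S)-1,3-bis(2,4,5-trimethoxyphenyl)butan-1-ol, C22H30O7 = 2 × C11H14O3 + H2O, with OH and CH3 syn in the zig-zag drawing of the Ar–C1–C2–C3–Ar chain. The structures are self-consistent and need no correction. The precursor needs no redesign beyond being delivered free of Lewis-basic triphenylphosphine oxide and of acid traces.

Assumption: the sense of induction of the confined acid cannot be predicted for this new reaction. The route is written for the enantiomer of the acid that the first screen shows to be the one leading to (1R,3S).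

**Step 1**
Reactants: 1 2,4,5-trimethoxybenzaldehyde; 2 methyltriphenylphosphonium bromide
Product: 4 2,4,5-trimethoxystyrene, via methylenetriphenylphosphorane 3 (not isolated)
Conditions: 2 (1.3 equiv), KOtBu (1.25 equiv), THF, 0 °C; then 1, 0 °C to rt; pentane trituration, plug of basic Al2O3; stored cold and dark, used fresh
Reagents that add atoms: none
Why: Wittig olefination, in which the non-stabilised ylide 3 adds to the aldehyde and the oxaphosphetane collapses to the terminal alkene and triphenylphosphine oxide; no stereocentre is formed and the aryl methyl ethers are inert to the base.

**Step 2**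
Reactants: 4 2,4,5-trimethoxystyrene (two molecules, one for each half of the product)
Product: 7 (1R,3S)-1,3-bis(2,4,5-trimethoxyphenyl)butan-1-ol, via 1-arylethyl cation 5 (not isolated), via dimeric C1 cation 6 (not isolated)
Conditions: the appropriate enantiomer of iIDP (confined N-triflyl iminoimidodiphosphoric acid built from two like-configured 3,3'-bis(2,4,6-triethylphenyl)-BINOL units, 5 mol %), wet CHCl3 (H2O set to 0.6 equiv per 4 by Karl Fischer titration), 0.05 M, −30 °C, 4 added over 6 h; Et3N quench at −30 °C; chromatography on Et3N-deactivated silica
Reagents that add atoms: water, O
Why: Proposed new method: the acid protonates the vinyl CH2 of one molecule of 4 to give the 2,4-dimethoxy-stabilised cation 5 as a contact ion pair with the chiral anion, 5 attacks the unsubstituted alkene terminus of a second molecule of 4 (C2–C3 bond, Markovnikov head-to-tail mode) to give the equally stabilised cation 6, and a water molecule hydrogen-bonded to the anion captures C1 (C1–O bond) while the proton returns to the catalyst. The closest known reaction types are the Brønsted acid-catalysed head-to-tail dimerisation of styrenes and the asymmetric Markovnikov hydrofunctionalisation (hydroalkoxylation, hydroarylation) of styrenes under confined imidodiphosphate-type acids. No ring is closed, so no mode of ring closure arises and both new bonds are acyclic. C3 is set in the C–C bond formation, where the anion pocket shields one face of planar cation 5 so that the alkene attacks the face leading to (3S); C1 is set in the hydration, where the anion places the water on the face of cation 6 leading to (1R), and since any re-ionisation at C1 would pass through the same ion pair this centre stays under catalyst control. The step needs hydration of 6 to win over proton loss to the but-1-ene, Friedel–Crafts closure onto C6 of ring B (indane) and chain growth, while 5 must prefer the alkene to water: the pocket should admit a second styrene beside the small cation 5 but only water beside the bulkier 6, the ortho- and para-methoxy groups of each ring make both cations long-lived enough to stay paired at −30 °C, and the identical rings remove any cross-selectivity question. Any 1-(2,4,5-trimethoxyphenyl)ethanol formed from 5 and water is expected to re-ionise to 5 under the same acid and so to act as a reservoir, not as a loss.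

**Compound list**

1 | 2,4,5-trimethoxybenzaldehyde | COc1cc(OC)c(C=O)cc1OC | starting material
2 | methyltriphenylphosphonium bromide | C[P+](c1ccccc1)(c1ccccc1)c1ccccc1.[Br-] | starting material
3 | methylenetriphenylphosphorane (ylide, formed in the flask) | C=P(c1ccccc1)(c1ccccc1)c1ccccc1 | intermediate
4 | 2,4,5-trimethoxystyrene (1-ethenyl-2,4,5-trimethoxybenzene) | C=Cc1cc(OC)c(OC)cc1OC | intermediate
5 | 1-(2,4,5-trimethoxyphenyl)ethyl cation, ion-paired with the catalyst anion | C[CH+]c1cc(OC)c(OC)cc1OC | intermediate
6 | (3S)-1,3-bis(2,4,5-trimethoxyphenyl)butan-1-yl cation, ion-paired with the catalyst anion | COc1cc(OC)c([CH+]C[C@H](C)c2cc(OC)c(OC)cc2OC)cc1OC | intermediate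
7 | (1R,3S)-1,3-bis(2,4,5-trimethoxyphenyl)butan-1-ol | COc1cc(OC)c([C@H](O)C[C@H](C)c2cc(OC)c(OC)cc2OC)cc1OC | target

**Step count and risks**

Total step count: 2. Longest linear sequence: 2 steps (1 → 4 → 7).

The route has only two steps, so both are ranked, the key step first.

1. Step 2 (Proposed new method). Several processes may defeat it:
- Facial discrimination at either cationic carbon may be poor, so that stereoisomers form.
- Proton loss from cation 6, its intramolecular Friedel–Crafts alkylation of ring B, or chain growth may outrun hydration.
- Ionisation of the product carbinol on warming may erode C1.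

Fallback by known chemistry, setting out from aldehyde 1 and returning to the route at target 7:
- Allylmagnesium bromide (THF, −78 to 0 °C) adds to 1 to give racemic 1-(2,4,5-trimethoxyphenyl)but-3-en-1-ol F1.
- Dess–Martin oxidation (NaHCO3, CH2Cl2) gives 1-(2,4,5-trimethoxyphenyl)but-3-en-1-one F2.
- Catalytic DBU (CH2Cl2, rt) moves the double bond into conjugation to give (E)-1-(2,4,5-trimethoxyphenyl)but-2-en-1-one F3.
- A Hayashi–Miyaura 1,4-addition of 2,4,5-trimethoxyphenylboronic acid (Rh(acac)(C2H4)2, (R)-BINAP, dioxane/H2O, 60 °C) sets C3 and should give (3S)-1,3-bis(2,4,5-trimethoxyphenyl)butan-1-one F4. The ligand enantiomer follows the accepted facial model of this reaction and its sense is to be confirmed on the first batch.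
- Corey–Bakshi–Shibata reduction ((S)-2-methyl-CBS-oxazaborolidine, BH3·SMe2, THF, −20 °C) sets C1 under reagent control, with the aryl group as the large substituent, and should give 7.

2. Step 1. The very electron-rich styrene may oligomerise under acid or heat during work-up. Residual triphenylphosphine oxide, a strong hydrogen-bond acceptor, may be carried over and bind the chiral acid of step 2.

Fallback, setting out from aldehyde 1 and returning at styrene 4, is a Peterson olefination:
- (Trimethylsilyl)methylmagnesium chloride (THF, 0 °C) adds to 1 to give 1-(2,4,5-trimethoxyphenyl)-2-(trimethylsilyl)ethanol F5.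
- KH (THF, 0 °C to rt) effects the base-mediated syn-elimination to 4.
- No acid and no phosphorus are involved, and the silicon by-product is volatile.

**Further compounds**

F1 | step 2 | 1-(2,4,5-trimethoxyphenyl)but-3-en-1-ol (racemic) | C=CCC(O)c1cc(OC)c(OC)cc1OC
F2 | step 2 | 1-(2,4,5-trimethoxyphenyl)but-3-en-1-one | C=CCC(=O)c1cc(OC)c(OC)cc1OC
F3 | step 2 | (E)-1-(2,4,5-trimethoxyphenyl)but-2-en-1-one | C/C=C/C(=O)c1cc(OC)c(OC)cc1OC
F4 | step 2 | (3S)-1,3-bis(2,4,5-trimethoxyphenyl)butan-1-one | COc1cc(OC)c(C(=O)C[C@H](C)c2cc(OC)c(OC)cc2OC)cc1OC
F5 | step 1 | 1-(2,4,5-trimethoxyphenyl)-2-(trimethylsilyl)ethanol (racemic) | C[Si](C)(C)CC(O)c1cc(OC)c(OC)cc1OC
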